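Methyl gyrophorate, the target, consists of three orsellinate rings (A, methyl ester; B, middle; C, terminal) linked through two aryl esters. In every ring the C6 methyl stands ortho to the carboxyl carbon C1. This is the site where a phloroglucinol carboxylate bears an oxygen equivalent to O2. The route therefore cuts all three C6–CH3 bonds and traces each back to a C6 triflate. One Stille reaction with tetramethylstannane makes the three bonds in a single operation on tridepside tris-triflate 9. Compound 9 has benzyl ethers on O2 and O4 of ring C and free, chelated O2–H groups on rings A and B. Acid 4, used twice, and methyl 2,4,6-trihydroxybenzoate supply all rings.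

Key step: step 8

Remark on the chemistry: the target has no stereocentre and no hindered axis (its SMILES carries no stereo descriptor), so it is achiral and no step has to set or protect configuration.

Labels: in each ring C1 bears the carboxyl carbon, O2 is the chelated oxygen, O4 is the para oxygen, and C6 is the carbon that ends up methylated. Tf = trifluoromethanesulfonyl, Bn = benzyl.

Design notes:
- **Ring C protection.** Ring C of the coupling substrate is benzylated on O2 as well as on O4. This costs no step, because acid 4 serves for rings B and C alike and both ethers fall in the last step. It also leaves ring C without an acidic OH during the hot palladium step.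
- **Order of assembly.** The chain grows from ring A to ring C. Each triflate is installed when the only free phenol is the intended one (step 2) or one of two equivalent ones (step 5). No triflation has to choose between chelated phenols of different rings.
- **Ester formation.** The ester links come from a free acid and a carbodiimide, not from a phenoxide attacking a triflate-bearing acyl donor, because phenoxides can also attack the sulfur of an activated aryl triflate.

Step 1
Reactants: 1 2,4,6-trihydroxybenzaldehyde
Product: 2 2,4-bis(benzyloxy)-6-hydroxybenzaldehyde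
Conditions: BnBr (2.05 equiv), K2CO3 (2.2 equiv), DMF, 0 °C to rt
Reagents that add atoms: benzyl bromide, BrCc1ccccc1
Why: Williamson ether synthesis: the unchelated O4–H and then one of the two equivalent ortho phenols are alkylated, whereas the last ortho OH is held in a strong hydrogen bond to the formyl oxygen and should stay free when only two equivalents of halide are offered.

Step 2
Reactants: 2 2,4-bis(benzyloxy)-6-hydroxybenzaldehyde
Product: 3 3,5-bis(benzyloxy)-2-formylphenyl triflate
Conditions: Tf2O (1.2 equiv), pyridine, CH2Cl2, 0 °C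
Reagents that add atoms: trifluoromethanesulfonic anhydride, O=S(=O)(OS(=O)(=O)C(F)(F)F)C(F)(F)F
Why: Standard O-triflation of a phenol with triflic anhydride and pyridine; 2 has a single free OH, so no site selectivity is needed, and the benzyl ethers and the aldehyde are inert.

Step 3
Reactants: 3 3,5-bis(benzyloxy)-2-formylphenyl triflate
Product: 4 2,4-bis(benzyloxy)-6-(triflyloxy)benzoic acid
Conditions: NaClO2, NaH2PO4, 2-methyl-2-butene, t-BuOH/THF/H2O, rt
Reagents that add atoms: sodium chlorite, [Na+].[O-]Cl=O
Why: Pinnick oxidation turns even 2,6-disubstituted benzaldehydes into acids in a weakly acidic buffer in which an aryl triflate is not hydrolysed, and the alkene traps hypochlorous acid before it can chlorinate the alkoxy-substituted ring.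

Step 4
Reactants: 4 2,4-bis(benzyloxy)-6-(triflyloxy)benzoic acid; 5 methyl 2,4,6-trihydroxybenzoate
Product: 6 methyl 4-{[2,4-bis(benzyloxy)-6-(triflyloxy)benzoyl]oxy}-2,6-dihydroxybenzoate
Conditions: DCC (1.1 equiv), DMAP (0.1 equiv), 5 (1.2 equiv), CH2Cl2/THF, 0 °C to rt
Reagents that add atoms: none
Why: Steglich esterification as used in classical depside couplings: O4–H of 5 is the only phenol that is neither hydrogen-bonded to nor flanked by the ester group, so it should take up the hindered acyl group selectively, helped by a small excess of 5.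

Step 5
Reactants: 6 methyl 4-{[2,4-bis(benzyloxy)-6-(triflyloxy)benzoyl]oxy}-2,6-dihydroxybenzoate
Product: 7 methyl 4-{[2,4-bis(benzyloxy)-6-(triflyloxy)benzoyl]oxy}-2-hydroxy-6-(triflyloxy)benzoate
Conditions: Tf2O (1.05 equiv), pyridine (3 equiv), CH2Cl2, −20 to 0 °C
Reagents that add atoms: trifluoromethanesulfonic anhydride, O=S(=O)(OS(=O)(=O)C(F)(F)F)C(F)(F)F
Why: O-Triflation that desymmetrises a 2,6-dihydroxybenzoate: O2 and O6 of ring A are equivalent, so either gives 7, and the first triflate makes the ring poorer in electrons and leaves the remaining OH fully chelated to the ester carbonyl, so one equivalent of anhydride should stop at the monotriflate.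

Step 6
Reactants: 7 methyl 4-{[2,4-bis(benzyloxy)-6-(triflyloxy)benzoyl]oxy}-2-hydroxy-6-(triflyloxy)benzoate
Product: 8 methyl 4-{[2,4-dihydroxy-6-(triflyloxy)benzoyl]oxy}-2-hydroxy-6-(triflyloxy)benzoate
Conditions: H2 (1 atm), 10% Pd/C, EtOAc, rt, no base
Reagents that add atoms: none
Why: Catalytic hydrogenolysis of aryl benzyl ethers; reduction of an aryl triflate on Pd/C needs an added amine or other base, so in neutral ethyl acetate at room temperature both triflates and both esters should persist.

Step 7
Reactants: 4 2,4-bis(benzyloxy)-6-(triflyloxy)benzoic acid; 8 methyl 4-{[2,4-dihydroxy-6-(triflyloxy)benzoyl]oxy}-2-hydroxy-6-(triflyloxy)benzoate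
Product: 9 tridepside tris-triflate, methyl 4-{[4-{[2,4-bis(benzyloxy)-6-(triflyloxy)benzoyl]oxy}-2-hydroxy-6-(triflyloxy)benzoyl]oxy}-2-hydroxy-6-(triflyloxy)benzoate
Conditions: DCC (1.1 equiv), DMAP (0.1 equiv), CH2Cl2, 0 °C to rt
Reagents that add atoms: none
Why: Second Steglich esterification: of the three phenols of 8 only O4–H of ring B is unchelated and unhindered, the same selectivity on which tridepside assembly from lecanorate-type diols rests, and catalytic DMAP at low temperature keeps exchange of the existing aryl ester slow.

Step 8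
Reactants: 9 tridepside tris-triflate; 10 tetramethylstannane
Product: 11 methyl 4-{[4-{[2,4-bis(benzyloxy)-6-methylbenzoyl]oxy}-2-hydroxy-6-methylbenzoyl]oxy}-2-hydroxy-6-methylbenzoate (methyl gyrophorate, ring C 2,4-di-O-benzyl ether)
Conditions: SnMe4 (9 equiv), Pd(PPh3)4 (15 mol %), LiCl (9 equiv), dry degassed DMF, 85 °C, sealed tube
Reagents that add atoms: tetramethylstannane, C[Sn](C)(C)C
Why: This is a Stille cross-coupling run three times on one substrate: Pd(0) adds oxidatively to each C6–OTf bond, chloride from LiCl takes the place of triflate on palladium, a methyl group passes from tin to palladium, and reductive elimination forms the C6–CH3 bond and returns Pd(0). The closest known reaction type is the palladium-catalysed methylation of salicylate-type aryl triflates that carry an ester ortho to the leaving group, done with methyl tin, boron or zinc reagents. No ring is closed and no stereocentre is formed. The step needs insertion at the three triflates only, and each of them is activated by its ortho carboxyl carbon, whereas the acyl–O bonds of the two depside esters and the benzyl ethers should not add to a Pd/PPh3 catalyst at this temperature. Methyl transfer must also outrun ring closure of the arylpalladium species of rings B and C onto the neighbouring aryloxy ring; that C–H arylation needs a carbonate or carboxylate base, none is present, and the large excess of stannane speeds transmetallation. Because the medium is neutral, the chelated O2–H groups of rings A and B, the base-labile aryl esters and the methyl ester should survive, and ring C offers no free phenol from which acyl migration could start.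

Step 9
Reactants: 11 methyl gyrophorate, ring C 2,4-di-O-benzyl ether
Product: 12 methyl gyrophorate, methyl 4-{[4-[(2,4-dihydroxy-6-methylbenzoyl)oxy]-2-hydroxy-6-methylbenzoyl]oxy}-2-hydroxy-6-methylbenzoate
Conditions: H2 (1 atm), 10% Pd/C, EtOAc/THF, rt
Reagents that add atoms: none
Why: Catalytic hydrogenolysis removes both ring C benzyl ethers under neutral conditions that leave the two depside esters, the methyl ester and the aryl methyl groups untouched.

Compound list
1 | 2,4,6-trihydroxybenzaldehyde | O=Cc1c(O)cc(O)cc1O | starting material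
2 | 2,4-bis(benzyloxy)-6-hydroxybenzaldehyde | O=Cc1c(O)cc(OCc2ccccc2)cc1OCc1ccccc1 | intermediate
3 | 3,5-bis(benzyloxy)-2-formylphenyl triflate | O=Cc1c(OS(=O)(=O)C(F)(F)F)cc(OCc2ccccc2)cc1OCc1ccccc1 | intermediate
4 | 2,4-bis(benzyloxy)-6-(triflyloxy)benzoic acid | OC(=O)c1c(OS(=O)(=O)C(F)(F)F)cc(OCc2ccccc2)cc1OCc1ccccc1 | intermediate
5 | methyl 2,4,6-trihydroxybenzoate | COC(=O)c1c(O)cc(O)cc1O | starting material
6 | methyl 4-{[2,4-bis(benzyloxy)-6-(triflyloxy)benzoyl]oxy}-2,6-dihydroxybenzoate | COC(=O)c1c(O)cc(OC(=O)c2c(OS(=O)(=O)C(F)(F)F)cc(OCc3ccccc3)cc2OCc2ccccc2)cc1O | intermediate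
7 | methyl 4-{[2,4-bis(benzyloxy)-6-(triflyloxy)benzoyl]oxy}-2-hydroxy-6-(triflyloxy)benzoate | COC(=O)c1c(OS(=O)(=O)C(F)(F)F)cc(OC(=O)c2c(OS(=O)(=O)C(F)(F)F)cc(OCc3ccccc3)cc2OCc2ccccc2)cc1O | intermediate
8 | methyl 4-{[2,4-dihydroxy-6-(triflyloxy)benzoyl]oxy}-2-hydroxy-6-(triflyloxy)benzoate | COC(=O)c1c(OS(=O)(=O)C(F)(F)F)cc(OC(=O)c2c(OS(=O)(=O)C(F)(F)F)cc(O)cc2O)cc1O | intermediate
9 | tridepside tris-triflate, ring C 2,4-di-O-benzyl | COC(=O)c1c(OS(=O)(=O)C(F)(F)F)cc(OC(=O)c2c(OS(=O)(=O)C(F)(F)F)cc(OC(=O)c3c(OS(=O)(=O)C(F)(F)F)cc(OCc4ccccc4)cc3OCc3ccccc3)cc2O)cc1O | intermediate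
10 | tetramethylstannane | C[Sn](C)(C)C | starting material
11 | methyl gyrophorate, ring C 2,4-di-O-benzyl ether | COC(=O)c1c(C)cc(OC(=O)c2c(C)cc(OC(=O)c3c(C)cc(OCc4ccccc4)cc3OCc3ccccc3)cc2O)cc1O | intermediate
12 | methyl gyrophorate (CNP0212402.0) | COC(=O)c1c(C)cc(OC(=O)c2c(C)cc(OC(=O)c3c(C)cc(O)cc3O)cc2O)cc1O | target

Total step count: 9. Longest linear sequence: 9 steps (1, 2, 3, 4, 6, 7, 8, 9, 11, 12).

Steps most likely to fail

**Step 8.**
- Risk: the coupling may stall after one or two of the three sites. The arylpalladium species of rings B and C may close onto the neighbouring aryloxy ring by C–H arylation. Long heating may let the aryl esters exchange.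
- Fallback: the same C6–CH3 bond is made once, on the monomer, and the depside is then built from rings that are already methylated. It sets out from 3 and comes back to the route at 11.
- Suzuki–Miyaura coupling of 3 with methylboronic acid (PdCl2(dppf), K3PO4, dioxane, 90 °C), where a base does no harm, should give 2,4-bis(benzyloxy)-6-methylbenzaldehyde F1. Pinnick oxidation should give 2,4-bis(benzyloxy)-6-methylbenzoic acid F2.
- Steglich coupling of F2 with commercial methyl orsellinate (COC(=O)c1c(C)cc(O)cc1O) should give methyl 4-{[2,4-bis(benzyloxy)-6-methylbenzoyl]oxy}-2-hydroxy-6-methylbenzoate F3. Hydrogenolysis should give methyl lecanorate F4, and a second Steglich coupling of F2 with F4 should give 11.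

**Step 7.**
- Risk: acylation of the weakly nucleophilic O4–H of ring B by a 2,6-disubstituted acid may be slow. An O-to-N acyl shift within the carbodiimide adduct, or DMAP-induced exchange of the depside ester already present, may then take over.
- Fallback: a base-free photochemical acylation in which ring C is delivered as a ketene. It sets out from 8 and comes back to the route at 12.
- Commercial 2,4,6-trihydroxybenzoic acid (OC(=O)c1c(O)cc(O)cc1O) with acetone, TFA and TFAA should give 5,7-dihydroxy-2,2-dimethyl-4H-1,3-benzodioxin-4-one F5. BnBr and K2CO3 should alkylate the unchelated oxygen to give 7-(benzyloxy)-5-hydroxy-2,2-dimethyl-4H-1,3-benzodioxin-4-one F6. Tf2O and pyridine should give 7-(benzyloxy)-2,2-dimethyl-4-oxo-4H-1,3-benzodioxin-5-yl triflate F7.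
- Irradiation of F7 at 300 nm in CH2Cl2 in the presence of 8 should expel acetone and form the quinoketene 3-(benzyloxy)-5-oxo-6-(oxomethylidene)cyclohexa-1,3-dien-1-yl triflate F8. The O4–H of ring B should trap it to give the tridepside tris-triflate with ring C 4-O-benzyl and free O2–H F9.
- The conditions of step 8 should convert F9 into methyl gyrophorate ring C 4-O-benzyl ether F10, and hydrogenolysis as in step 9 should give 12.

**Step 5.**
- Risk: sulfonylation may not stop cleanly after the first of the two equivalent ring A phenols, or it may remain incomplete when the anhydride is rationed.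
- Fallback: ring A takes its triflate from acid 4, in which the triflate was installed on a single free phenol. It sets out from 4 and comes back to the route at 7.
- MeI and KHCO3 in DMF should give methyl 2,4-bis(benzyloxy)-6-(triflyloxy)benzoate F11. Neutral hydrogenolysis (H2, Pd/C, EtOAc) should give methyl 2,4-dihydroxy-6-(triflyloxy)benzoate F12. Steglich coupling of 4 with the unchelated O4–H of F12 should give 7.

Further compounds
F1 | step 8 | 2,4-bis(benzyloxy)-6-methylbenzaldehyde | Cc1cc(OCc2ccccc2)cc(OCc2ccccc2)c1C=O
F2 | step 8 | 2,4-bis(benzyloxy)-6-methylbenzoic acid | Cc1cc(OCc2ccccc2)cc(OCc2ccccc2)c1C(=O)O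
F3 | step 8 | methyl 4-{[2,4-bis(benzyloxy)-6-methylbenzoyl]oxy}-2-hydroxy-6-methylbenzoate | COC(=O)c1c(C)cc(OC(=O)c2c(C)cc(OCc3ccccc3)cc2OCc2ccccc2)cc1O
F4 | step 8 | methyl lecanorate | COC(=O)c1c(C)cc(OC(=O)c2c(C)cc(O)cc2O)cc1O
F5 | step 7 | 5,7-dihydroxy-2,2-dimethyl-4H-1,3-benzodioxin-4-one | CC1(C)OC(=O)c2c(O)cc(O)cc2O1
F6 | step 7 | 7-(benzyloxy)-5-hydroxy-2,2-dimethyl-4H-1,3-benzodioxin-4-one | CC1(C)OC(=O)c2c(O)cc(OCc3ccccc3)cc2O1
F7 | step 7 | 7-(benzyloxy)-2,2-dimethyl-4-oxo-4H-1,3-benzodioxin-5-yl triflate | CC1(C)OC(=O)c2c(OS(=O)(=O)C(F)(F)F)cc(OCc3ccccc3)cc2O1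
F8 | step 7 | 3-(benzyloxy)-5-oxo-6-(oxomethylidene)cyclohexa-1,3-dien-1-yl triflate (quinoketene) | O=C=C1C(=O)C=C(OCc2ccccc2)C=C1OS(=O)(=O)C(F)(F)F
F9 | step 7 | tridepside tris-triflate with ring C 4-O-benzyl and free O2–H | COC(=O)c1c(OS(=O)(=O)C(F)(F)F)cc(OC(=O)c2c(OS(=O)(=O)C(F)(F)F)cc(OC(=O)c3c(OS(=O)(=O)C(F)(F)F)cc(OCc4ccccc4)cc3O)cc2O)cc1O
F10 | step 7 | methyl gyrophorate ring C 4-O-benzyl ether | COC(=O)c1c(C)cc(OC(=O)c2c(C)cc(OC(=O)c3c(C)cc(OCc4ccccc4)cc3O)cc2O)cc1O
F11 | step 5 | methyl 2,4-bis(benzyloxy)-6-(triflyloxy)benzoate | COC(=O)c1c(OS(=O)(=O)C(F)(F)F)cc(OCc2ccccc2)cc1OCc1ccccc1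
F12 | step 5 | methyl 2,4-dihydroxy-6-(triflyloxy)benzoate | COC(=O)c1c(OS(=O)(=O)C(F)(F)F)cc(O)cc1O
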